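## Retrosynthetic overview

1. The furan and pyran rings are opened together: the cis-fused bicyclic ketal comes from a keto diol (aryl–CH2–CH(COCH3)–CH(CH3)–CH2OH next to a free phenol). Acid closes both rings under thermodynamic control, so the single fixed CH–CH3 centre sets the ring-fusion and ketal centres.
2. The aryl–CH2 bond of that keto diol is made by Pd-catalysed ring-opening cross-coupling of a 1-methyl-2-alkylcyclopropanol (Kulinkovich reaction of ethyl acetate with a Roche-ester-derived alkene) with the 11-bromo macrolide.
3. The 12-membered lactone is closed by Mitsunobu macrolactonisation (inversion, S to R) of a seco acid; bromination next to the ring CH2 follows.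
4. The aryl–C(chain) bond is made by a carboxylate-directed, Ru-catalysed ortho C–H alkylation of 2-methoxy-4-(methoxymethoxy)benzoic acid with (S)-non-8-en-2-ol (from (S)-propylene oxide and a hexenyl Grignard reagent).
5. The arene comes from resorcinol by Kolbe–Schmitt carboxylation. Ring order: benzene (present from the start), then macrolactone, then furan and pyran together.

Assumption: the configuration is taken exactly as written in the SMILES, i.e. R at the lactone O–CH(CH3) carbon and S at the CH–CH3, ring-fusion CH and ketal carbons of the furo-pyran part.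

## Route

Step 1
Reactants: 1 resorcinol
Product: 2 2,4-dihydroxybenzoic acid
Conditions: KHCO3 (5 equiv), H2O, CO2 (1 atm), 100 °C; then HCl
Reagents that add atoms: potassium hydrogen carbonate as source of carbon dioxide, [K+].OC([O-])=O (CO2, O=C=O)
Why: Kolbe–Schmitt carboxylation of the resorcinol anion takes place ortho to one hydroxyl and para to the other, the standard preparation of β-resorcylic acid.

Step 2
Reactants: 2 2,4-dihydroxybenzoic acid
Product: 3 methoxymethyl 2-hydroxy-4-(methoxymethoxy)benzoate
Conditions: MOMCl (2.2 equiv), i-Pr2NEt (3 equiv), CH2Cl2, 0 °C to rt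
Reagents that add atoms: chloromethyl methyl ether, COCCl
Why: O-alkylation (MOM protection) takes the carboxylate and the free 4-OH, while the 2-OH is held in a hydrogen bond to the carbonyl group and stays free.

Step 3
Reactants: 3 methoxymethyl 2-hydroxy-4-(methoxymethoxy)benzoate
Product: 4 methoxymethyl 2-methoxy-4-(methoxymethoxy)benzoate
Conditions: MeI (3 equiv), K2CO3, DMF, 45 °C
Reagents that add atoms: iodomethane, CI
Why: Williamson methylation of the remaining chelated phenol installs the aryl methyl ether of the target.

Step 4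
Reactants: 4 methoxymethyl 2-methoxy-4-(methoxymethoxy)benzoate
Product: 5 2-methoxy-4-(methoxymethoxy)benzoic acid
Conditions: LiOH·H2O, THF/H2O (3:1), rt; then 1 M HCl to pH 3, 0 °C
Reagents that add atoms: lithium hydroxide, [Li+].[OH-]
Why: Saponification of the unhindered acetal ester is fast at room temperature and leaves the aryl MOM ether intact, freeing the carboxylic acid that directs the next C–H step.

Step 5
Reactants: 6 (S)-propylene oxide, 7 6-bromohex-1-ene
Product: 9 (S)-non-8-en-2-ol, via hex-5-en-1-ylmagnesium bromide 8 (not isolated)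
Conditions: Mg, THF, rt; then CuI (10 mol %), 6, THF, −30 to 0 °C; then 1 M HCl
Reagents that add atoms: none
Why: Copper-catalysed Grignard opening of the terminal epoxide occurs by SN2 attack at the CH2 carbon, so the stereocentre of 6 is carried unchanged into the (S)-alcohol.

Step 6
Reactants: 5 2-methoxy-4-(methoxymethoxy)benzoic acid, 9 (S)-non-8-en-2-ol
Product: 10 2-[(8S)-8-hydroxynonyl]-6-methoxy-4-(methoxymethoxy)benzoic acid
Conditions: [Ru(p-cymene)Cl2]2 (5 mol %), K3PO4 (0.5 equiv), 9 (1.5 equiv), t-AmOH, 90 °C, Ar
Reagents that add atoms: none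
Why: Proposed new method: carboxylate-directed Ru(II)-catalysed anti-Markovnikov hydroarylation of an unactivated terminal alkene by a free benzoic acid; the carboxylate of 5 binds Ru, concerted metalation–deprotonation at the only free ortho C–H (the other ortho position carries OMe) gives a five-membered ruthenacycle, the alkene of 9 inserts 1,2 into the Ru–aryl bond with the aryl group going to the CH2 terminus, and with no β-leaving group present the seven-membered alkyl ruthenacycle is protonated by substrate acid or t-AmOH to release the linear chain; the closest known reaction types are the Ru(II)-catalysed ortho C–H allylation and alkyne hydroarylation of benzoic acids (same ruthenacycle and insertion regiochemistry) and the Ru(II)-carboxylate anti-Markovnikov hydroarylation of 1-alkenes with N-directing groups; no stereocentre is formed and the remote (S)-carbinol is not touched.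

Step 7
Reactants: 10 2-[(8S)-8-hydroxynonyl]-6-methoxy-4-(methoxymethoxy)benzoic acid
Product: 11 (3R)-14-methoxy-12-(methoxymethoxy)-3-methyl-3,4,5,6,7,8,9,10-octahydro-1H-2-benzoxacyclododecin-1-one (lasiodiplodin MOM ether)
Conditions: PPh3, DIAD, toluene (3 mM, slow addition), 0 °C to rt
Reagents that add atoms: none
Why: Mitsunobu macrolactonisation lets the hindered carboxylate act as the nucleophile on the alkoxyphosphonium ion, closing the 12-membered ring with SN2 inversion so that the (S)-alcohol gives the (R)-lactone centre.

Step 8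
Reactants: 11 lasiodiplodin MOM ether
Product: 12 (3R)-11-bromo-14-methoxy-12-(methoxymethoxy)-3-methyl-3,4,5,6,7,8,9,10-octahydro-1H-2-benzoxacyclododecin-1-one
Conditions: NBS (1.05 equiv), MeCN, 0 °C, dark
Reagents that add atoms: N-bromosuccinimide, O=C1CCC(=O)N1Br
Why: Electrophilic aromatic bromination is expected at position 11 (ortho to OMOM, para to OMe, next to the ring CH2), as in the halogenation of 2,4-dialkoxy-6-alkylbenzoates, and not at the position flanked by two alkoxy groups.

Step 9
Reactants: 13 methyl (R)-3-hydroxy-2-methylpropanoate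
Product: 14 methyl (R)-3-((tert-butyldimethylsilyl)oxy)-2-methylpropanoate
Conditions: TBSCl, imidazole, CH2Cl2, rt
Reagents that add atoms: tert-butyldimethylsilyl chloride, CC(C)(C)[Si](C)(C)Cl
Why: Silylation of the primary alcohol protects it through the organometallic steps and leaves the stereocentre untouched.

Step 10
Reactants: 14 methyl (R)-3-((tert-butyldimethylsilyl)oxy)-2-methylpropanoate
Product: 15 (R)-3-((tert-butyldimethylsilyl)oxy)-2-methylpropanal
Conditions: DIBAL-H (1.05 equiv), CH2Cl2, −78 °C; then aq. Rochelle salt
Reagents that add atoms: none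
Why: Partial ester reduction with DIBAL-H stops at the tetrahedral aluminium hemiacetal at −78 °C and gives the aldehyde on work-up without touching the α-stereocentre.

Step 11
Reactants: 15 (R)-3-((tert-butyldimethylsilyl)oxy)-2-methylpropanal
Product: 16 (S)-tert-butyldimethyl((2-methylbut-3-en-1-yl)oxy)silane
Conditions: Ph3PCH3Br, KHMDS, THF, −78 to 0 °C
Reagents that add atoms: methyltriphenylphosphonium bromide, C[P+](c1ccccc1)(c1ccccc1)c1ccccc1.[Br-]
Why: Wittig methylenation at low temperature converts the aldehyde into the terminal alkene without α-epimerisation (the descriptor changes from R to S only because the CIP priorities change).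

Step 12
Reactants: 16 (S)-tert-butyldimethyl((2-methylbut-3-en-1-yl)oxy)silane, 17 ethyl acetate
Product: 18 2-[(2S)-1-((tert-butyldimethylsilyl)oxy)propan-2-yl]-1-methylcyclopropan-1-ol (mixture of ring diastereomers)
Conditions: c-C5H9MgCl (4.5 equiv, slow addition), Ti(Oi-Pr)4 (1 equiv), 17 (1.5 equiv), THF, rt; then 1 M HCl, 0 °C
Reagents that add atoms: none
Why: Kulinkovich hydroxycyclopropanation in its olefin-exchange mode: the titanacyclopropane made from the cyclopentyl Grignard reagent exchanges with alkene 16 and adds twice to the ester; the two new ring stereocentres do not matter because both are destroyed or equilibrated later.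

Step 13
Reactants: 12 the 11-bromo macrolide, 18 the cyclopropanol
Product: 19 (3R)-11-[(3S)-2-acetyl-4-((tert-butyldimethylsilyl)oxy)-3-methylbutyl]-14-methoxy-12-(methoxymethoxy)-3-methyl-3,4,5,6,7,8,9,10-octahydro-1H-2-benzoxacyclododecin-1-one (mixture of epimers at the acetyl-bearing carbon)
Conditions: Pd(OAc)2 (10 mol %), XPhos (20 mol %), Cs2CO3 (2 equiv), 18 (1.5 equiv), toluene, 80 °C
Reagents that add atoms: none
Why: Palladium homoenolate cross-coupling: the Pd(II) alkoxide of the cyclopropanol undergoes β-carbon elimination at the less substituted ring bond and the resulting primary alkyl–Pd–aryl species reductively eliminates to form the aryl–CH2 bond; the acetyl-bearing carbon forms as an epimer mixture that is equilibrated in step 14.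

Step 14
Reactants: 19 the β-aryl ketone
Product: 21 lasiodiplactone A, via keto diol 20 (not isolated)
Conditions: p-TsOH·H2O (0.3 equiv), MeOH, 45 °C; then evaporate, CH2Cl2, 4 Å MS, rt
Reagents that add atoms: none
Why: Acid removes the MOM and TBS groups and the keto diol closes to the bicyclic ketal (intramolecular double ketalisation); the acetyl-bearing carbon epimerises through the enol or enol ether and the ketal is necessarily cis-fused, so under thermodynamic control the fixed (S)-CH–CH3 centre places its methyl group trans to the benzylic CH2 on the convex face, giving the (S) ring-fusion and (S) ketal centres.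

## Compound list

1 | resorcinol | Oc1cccc(O)c1 | starting material
2 | 2,4-dihydroxybenzoic acid | OC(=O)c1ccc(O)cc1O | intermediate
3 | methoxymethyl 2-hydroxy-4-(methoxymethoxy)benzoate | COCOC(=O)c1ccc(OCOC)cc1O | intermediate
4 | methoxymethyl 2-methoxy-4-(methoxymethoxy)benzoate | COCOC(=O)c1ccc(OCOC)cc1OC | intermediate
5 | 2-methoxy-4-(methoxymethoxy)benzoic acid | COCOc1ccc(C(=O)O)c(OC)c1 | intermediate
6 | (S)-propylene oxide | C[C@H]1CO1 | starting material
7 | 6-bromohex-1-ene | C=CCCCCBr | starting material
8 | hex-5-en-1-ylmagnesium bromide | C=CCCCC[Mg]Br | intermediate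
9 | (S)-non-8-en-2-ol | C[C@H](O)CCCCCC=C | intermediate
10 | 2-[(8S)-8-hydroxynonyl]-6-methoxy-4-(methoxymethoxy)benzoic acid | COCOc1cc(CCCCCCC[C@H](C)O)c(C(=O)O)c(OC)c1 | intermediate
11 | (3R)-14-methoxy-12-(methoxymethoxy)-3-methyl-3,4,5,6,7,8,9,10-octahydro-1H-2-benzoxacyclododecin-1-one | COc1cc(OCOC)cc2c1C(=O)O[C@H](C)CCCCCCC2 | intermediate
12 | (3R)-11-bromo-14-methoxy-12-(methoxymethoxy)-3-methyl-3,4,5,6,7,8,9,10-octahydro-1H-2-benzoxacyclododecin-1-one | COc1cc(OCOC)c(Br)c2c1C(=O)O[C@H](C)CCCCCCC2 | intermediate
13 | methyl (R)-3-hydroxy-2-methylpropanoate | COC(=O)[C@H](C)CO | starting material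
14 | methyl (R)-3-((tert-butyldimethylsilyl)oxy)-2-methylpropanoate | COC(=O)[C@H](C)CO[Si](C)(C)C(C)(C)C | intermediate
15 | (R)-3-((tert-butyldimethylsilyl)oxy)-2-methylpropanal | O=C[C@H](C)CO[Si](C)(C)C(C)(C)C | intermediate
16 | (S)-tert-butyldimethyl((2-methylbut-3-en-1-yl)oxy)silane | C=C[C@H](C)CO[Si](C)(C)C(C)(C)C | intermediate
17 | ethyl acetate | CCOC(C)=O | starting material
18 | 2-[(2S)-1-((tert-butyldimethylsilyl)oxy)propan-2-yl]-1-methylcyclopropan-1-ol (ring diastereomers) | CC1(O)CC1[C@H](C)CO[Si](C)(C)C(C)(C)C | intermediate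
19 | (3R)-11-[(3S)-2-acetyl-4-((tert-butyldimethylsilyl)oxy)-3-methylbutyl]-14-methoxy-12-(methoxymethoxy)-3-methyl-3,4,5,6,7,8,9,10-octahydro-1H-2-benzoxacyclododecin-1-one (epimers at the acetyl-bearing carbon) | COc1cc(OCOC)c(CC(C(C)=O)[C@H](C)CO[Si](C)(C)C(C)(C)C)c2c1C(=O)O[C@H](C)CCCCCCC2 | intermediate
20 | (3R)-11-[(3S)-2-acetyl-4-hydroxy-3-methylbutyl]-12-hydroxy-14-methoxy-3-methyl-3,4,5,6,7,8,9,10-octahydro-1H-2-benzoxacyclododecin-1-one (keto diol) | COc1cc(O)c(CC(C(C)=O)[C@H](C)CO)c2c1C(=O)O[C@H](C)CCCCCCC2 | intermediate
21 | lasiodiplactone A | COc1cc2c(c3c1C(=O)O[C@H](C)CCCCCCC3)C[C@H]1[C@H](C)CO[C@@]1(C)O2 | target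

## Step count and risks

Total step count: 14. Longest linear sequence: 9 steps (steps 1–4, 6–8, 13, 14, from resorcinol).

The three steps most likely to fail:

Step 6 (the new C–H alkylation). The risks are alkene isomerisation by Ru–H species, β-hydride elimination instead of protodemetalation, and low turnover with a weakly coordinating carboxylate. The fallback uses known chemistry and sets out from 5 and 6. Ru-catalysed carboxylate-directed ortho-allylation of 5 with allyl acetate ([Ru(p-cymene)Cl2]2, K3PO4, Cl3CCH2OH, 50 °C) gives 2-allyl-6-methoxy-4-(methoxymethoxy)benzoic acid F1. Epoxide 6 is opened with pent-4-enylmagnesium bromide and CuI to give (S)-oct-7-en-2-ol F2. Mitsunobu esterification of F1 with F2 (inversion) gives (R)-oct-7-en-2-yl 2-allyl-6-methoxy-4-(methoxymethoxy)benzoate F3. Ring-closing metathesis (Grubbs II, CH2Cl2, 2 mM, 40 °C) gives the 12-membered cycloalkene (3R)-14-methoxy-12-(methoxymethoxy)-3-methyl-3,4,5,6,7,10-hexahydro-1H-2-benzoxacyclododecin-1-one F4 as an E/Z mixture. Hydrogenation (H2, Pd/C, EtOAc) saturates the ring alkene and the fallback comes back to the route at 11.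

Step 12 (olefin-exchange Kulinkovich reaction). Ligand exchange onto an alkene branched at the allylic carbon can be slow and the yield modest. The fallback sets out from 16 and replaces exchange by a preformed Grignard reagent. Hydroboration–oxidation (9-BBN; NaOH, H2O2) gives (S)-4-((tert-butyldimethylsilyl)oxy)-3-methylbutan-1-ol F5. Appel bromination (CBr4, PPh3) gives (S)-(4-bromo-2-methylbutoxy)(tert-butyl)dimethylsilane F6. Magnesium in THF gives (S)-[4-((tert-butyldimethylsilyl)oxy)-3-methylbutyl]magnesium bromide F7. A classical Kulinkovich reaction of 17 with F7 (2.2 equiv) and Ti(Oi-Pr)4 comes back to the route at 18.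

Step 13 (Pd homoenolate coupling). The aryl bromide is electron-rich and flanked on both sides, and the α-branched homoenolate can lose a β-hydride to give the enone and reduced arene. The fallback avoids the bromide and the cross-coupling and sets out from 11 and 18. p-TsOH in MeOH removes the MOM group of 11 to give (R)-lasiodiplodin F8. Oxidative ring opening of 18 (Pd(OAc)2 cat., O2, DMSO, 80 °C) gives (S)-5-((tert-butyldimethylsilyl)oxy)-4-methyl-3-methylidenepentan-2-one F9. Acid-mediated Friedel–Crafts-type Michael addition of F8 through its position 11 to F9, with desilylation and ketalisation in the same pot (p-TsOH, MeOH/toluene, 60 °C; the conjugate-addition/ketalisation route known for xyloketal-type ketals), comes back to the route at 21.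

## Further compounds

F1 | step 6 | 2-allyl-6-methoxy-4-(methoxymethoxy)benzoic acid | C=CCc1cc(OCOC)cc(OC)c1C(=O)O
F2 | step 6 | (S)-oct-7-en-2-ol | C[C@H](O)CCCCC=C
F3 | step 6 | (R)-oct-7-en-2-yl 2-allyl-6-methoxy-4-(methoxymethoxy)benzoate | C=CCc1cc(OCOC)cc(OC)c1C(=O)O[C@H](C)CCCCC=C
F4 | step 6 | (3R)-14-methoxy-12-(methoxymethoxy)-3-methyl-3,4,5,6,7,10-hexahydro-1H-2-benzoxacyclododecin-1-one (E/Z) | COc1cc(OCOC)cc2c1C(=O)O[C@H](C)CCCCC=CC2
F5 | step 12 | (S)-4-((tert-butyldimethylsilyl)oxy)-3-methylbutan-1-ol | OCC[C@H](C)CO[Si](C)(C)C(C)(C)C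
F6 | step 12 | (S)-(4-bromo-2-methylbutoxy)(tert-butyl)dimethylsilane | BrCC[C@H](C)CO[Si](C)(C)C(C)(C)C
F7 | step 12 | (S)-[4-((tert-butyldimethylsilyl)oxy)-3-methylbutyl]magnesium bromide | Br[Mg]CC[C@H](C)CO[Si](C)(C)C(C)(C)C
F8 | step 13 | (R)-lasiodiplodin | COc1cc(O)cc2c1C(=O)O[C@H](C)CCCCCCC2
F9 | step 13 | (S)-5-((tert-butyldimethylsilyl)oxy)-4-methyl-3-methylidenepentan-2-one | C=C(C(C)=O)[C@H](C)CO[Si](C)(C)C(C)(C)C
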